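**Plan**

- Labels: ring A is the methoxyquinone (C1=O, C2–OMe, C3–H, C4=O, C5–O5, C6–CH2), ring B the 1,4-phenylene, ring C the phenol ring, ring D the 1,3-phenylene (C1 carries the bridge, C3 carries O5). The macrocycle is 18-membered.
- Cuts, in retrosynthetic order: quinone back to its hydroquinone, held as the O1,O4-dibenzyl ether; then the ring bond O5(ring A)–C3(ring D), by intramolecular Ullmann etherification; then both ethano bridges as C=C (two Wittig reactions); then the ring B–O–ring C ether (SNAr).
- Enabling feature: at the hydroquinone dibenzyl ether level O5 is the only free OH and a pure phenoxide O-nucleophile (as a hydroxyquinone it would be an ambident vinylogous carboxylate). C3 of ring D has CH neighbours (C2, C4) on both sides, so a bromine there is unhindered and survives the assembly.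
- Forward: ring A salicylaldehyde 7 from methoxyhydroquinone; B–O–C ether, then ring D by Wittig; ester to phosphonium salt; ring A by Wittig; diimide; ring closure; hydrogenolysis and oxidation remove the helpers.
- Stereochemistry: the target has no stereocentre, so none is set.

Key step: step 11

Remark: the alkenes formed in steps 6 and 9 are expected as E/Z mixtures and are drawn without geometry; both are saturated in step 10.

**Route**

Step 1
Reactants: 1 2-methoxybenzene-1,4-diol
Product: 2 1,4-bis(benzyloxy)-2-methoxybenzene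
Conditions: BnBr, K2CO3, DMF, N2, rt to 60 °C
Reagents that add atoms: benzyl bromide (BrCc1ccccc1)
Why: Williamson etherification of both phenolic hydroxyls under nitrogen should install the two benzyl ethers that hold ring A at the hydroquinone level until step 12.

Step 2
Reactants: 2 1,4-bis(benzyloxy)-2-methoxybenzene
Product: 4 2,5-bis(benzyloxy)-4-methoxybenzaldehyde, via iminium chloride 3 (not isolated)
Conditions: POCl3, DMF, 0 to 75 °C; then ice-water
Reagents that add atoms: N,N-dimethylformamide (CN(C)C=O); water (O)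
Why: Vilsmeier–Haack formylation of a 1,2,4-trialkoxybenzene should go to the position para to OMe and ortho to OBn, which has only one substituted neighbour, as with 1,2,4-trimethoxybenzene.

Step 3
Reactants: 4 2,5-bis(benzyloxy)-4-methoxybenzaldehyde
Product: 6 2,5-bis(benzyloxy)-4-methoxyphenol, via aryl formate 5 (not isolated)
Conditions: mCPBA, CH2Cl2, 0 °C to rt; then K2CO3 (cat.), MeOH, rt
Reagents that add atoms: mCPBA (OOC(=O)c1cccc(Cl)c1)
Why: Baeyer–Villiger oxidation of an electron-rich benzaldehyde should proceed with aryl migration (Dakin-type) to the formate, which methanolysis cleaves to the phenol whose oxygen becomes O5.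

Step 4
Reactants: 6 2,5-bis(benzyloxy)-4-methoxyphenol
Product: 7 3,6-bis(benzyloxy)-2-hydroxy-5-methoxybenzaldehyde
Conditions: MgCl2, Et3N, (CH2O)n, MeCN, reflux; then 1 M HCl
Reagents that add atoms: paraformaldehyde, as formaldehyde (C=O)
Why: Magnesium-phenoxide-directed ortho-formylation (Casnati–Skattebøl) can only reach the single free ortho position, and the hydroxymethyl intermediate is oxidised to the aldehyde by a second equivalent of formaldehyde.

Step 5
Reactants: 8 4-(benzyloxy)-3-hydroxybenzaldehyde; 9 methyl 4-fluorobenzoate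
Product: 10 methyl 4-[2-(benzyloxy)-5-formylphenoxy]benzoate
Conditions: K2CO3, DMSO, 120 °C
Reagents that add atoms: none
Why: Nucleophilic aromatic substitution of the fluoride para to the ester by the phenoxide should give the ring B–O–ring C ether with two carbonyl groups of different kind.

Step 6
Reactants: 10 methyl 4-[2-(benzyloxy)-5-formylphenoxy]benzoate; 11 (3-bromobenzyl)triphenylphosphonium bromide
Product: 13 methyl 4-{2-(benzyloxy)-5-[2-(3-bromophenyl)ethenyl]phenoxy}benzoate (E/Z mixture), via ylide 12 (not isolated)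
Conditions: K2CO3, 18-crown-6 (cat.), CH2Cl2, reflux
Reagents that add atoms: none
Why: Wittig olefination with a semi-stabilised benzylic ylide should take the aldehyde only and leave the methyl ester untouched.

Step 7
Reactants: 13 methyl 4-{2-(benzyloxy)-5-[2-(3-bromophenyl)ethenyl]phenoxy}benzoate
Product: 14 (4-{2-(benzyloxy)-5-[2-(3-bromophenyl)ethenyl]phenoxy}phenyl)methanol
Conditions: i-Bu2AlH, CH2Cl2, −78 to 0 °C; then aq. Rochelle salt
Reagents that add atoms: none
Why: Hydride reduction of the ester to the benzylic alcohol should leave the aryl bromide, the alkene and the benzyl ether alone.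

Step 8
Reactants: 14 (4-{2-(benzyloxy)-5-[2-(3-bromophenyl)ethenyl]phenoxy}phenyl)methanol
Product: 15 (4-{2-(benzyloxy)-5-[2-(3-bromophenyl)ethenyl]phenoxy}benzyl)triphenylphosphonium bromide
Conditions: PPh3·HBr, MeCN, reflux
Reagents that add atoms: triphenylphosphine hydrobromide ([PH+](c1ccccc1)(c1ccccc1)c1ccccc1.[Br-])
Why: Acid-promoted ionisation of the para-aryloxybenzyl alcohol and capture of the stabilised benzylic cation by the phosphine (SN1-type phosphonium salt formation) should give the salt in one operation.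

Step 9
Reactants: 15 (4-{2-(benzyloxy)-5-[2-(3-bromophenyl)ethenyl]phenoxy}benzyl)triphenylphosphonium bromide; 7 3,6-bis(benzyloxy)-2-hydroxy-5-methoxybenzaldehyde
Product: 17 3,6-bis(benzyloxy)-2-[2-(4-{2-(benzyloxy)-5-[2-(3-bromophenyl)ethenyl]phenoxy}phenyl)ethenyl]-4-methoxyphenol (E/Z mixture), via ylide 16 (not isolated)
Conditions: KOtBu (2.3 equiv), THF, 0 to 60 °C; then aq. NH4Cl
Reagents that add atoms: none
Why: Wittig olefination should join ring A to ring B, one equivalent of base forming the ylide and the second holding the ortho-hydroxyl as its phenoxide.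

Step 10
Reactants: 17 3,6-bis(benzyloxy)-2-[2-(4-{2-(benzyloxy)-5-[2-(3-bromophenyl)ethenyl]phenoxy}phenyl)ethenyl]-4-methoxyphenol
Product: 18 3,6-bis(benzyloxy)-2-[2-(4-{2-(benzyloxy)-5-[2-(3-bromophenyl)ethyl]phenoxy}phenyl)ethyl]-4-methoxyphenol
Conditions: TsNHNH2 (excess), NaOAc, THF/H2O, N2, reflux
Reagents that add atoms: none
Why: Diimide reduction (concerted syn transfer of two hydrogens) should saturate both stilbene bonds while sparing the C–Br bond and the benzyl ethers, which hydrogenation over palladium would not.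

Step 11
Reactants: 18 3,6-bis(benzyloxy)-2-[2-(4-{2-(benzyloxy)-5-[2-(3-bromophenyl)ethyl]phenoxy}phenyl)ethyl]-4-methoxyphenol
Product: 19 macrocyclic tribenzyl ether (hydroquinone form of the target with O1, O4 and the ring C oxygen benzylated)
Conditions: CuBr·SMe2 (3 equiv), Cs2CO3, degassed pyridine, 110 °C, slow addition of 18 to about 2 mM
Reagents that add atoms: none
Why: Cs2CO3 turns the only free hydroxyl, O5 of ring A, into the phenoxide, which binds monovalent copper; oxidative addition of the ring D C3–Br bond and C–O reductive elimination from the trivalent aryl(aryloxy)copper species form the O5–C3 bond. The closest known reaction type is the intramolecular Ullmann diaryl ether macrocyclisation used for 14- to 18-membered cyclophane ethers, including phenols flanked on both sides. The 18-membered ring is closed end to end, phenoxide oxygen onto an sp2 carbon with the two ethano bridges as hinges; copper is in excess, so slow addition keeps 18 dilute without slowing copper phenoxide formation. No stereocentre is formed. The chemoselectivity needed is built into 18: O1, O4 and the ring C oxygen are benzyl ethers, there is a single C–Br bond, and C3 of ring D has CH neighbours, so all hindrance lies on the phenoxide side.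

Step 12
Reactants: 19 macrocyclic tribenzyl ether
Product: 21 CNP0332646.0, via hydroquinone 20 (not isolated)
Conditions: H2 (1 atm), Pd/C, EtOAc/MeOH, rt; filter; then Ag2O, MgSO4, EtOAc, rt
Reagents that add atoms: none
Why: Hydrogenolysis of the three benzyl ethers should free the ring A hydroquinone and the ring C phenol, and Ag2O should oxidise only the electron-rich 1,4-diol to the quinone, since the ring C phenol is a mono-phenol.

**Compound list**

1 | 2-methoxybenzene-1,4-diol | COc1cc(O)ccc1O | starting material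
2 | 1,4-bis(benzyloxy)-2-methoxybenzene | COc1cc(OCc2ccccc2)ccc1OCc1ccccc1 | intermediate
3 | N-[2,5-bis(benzyloxy)-4-methoxybenzylidene]-N-methylmethanaminium chloride | COc1cc(OCc2ccccc2)c(C=[N+](C)C)cc1OCc1ccccc1.[Cl-] | intermediate (not isolated)
4 | 2,5-bis(benzyloxy)-4-methoxybenzaldehyde | COc1cc(OCc2ccccc2)c(C=O)cc1OCc1ccccc1 | intermediate
5 | 2,5-bis(benzyloxy)-4-methoxyphenyl formate | COc1cc(OCc2ccccc2)c(OC=O)cc1OCc1ccccc1 | intermediate (not isolated)
6 | 2,5-bis(benzyloxy)-4-methoxyphenol | COc1cc(OCc2ccccc2)c(O)cc1OCc1ccccc1 | intermediate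
7 | 3,6-bis(benzyloxy)-2-hydroxy-5-methoxybenzaldehyde | COc1cc(OCc2ccccc2)c(O)c(C=O)c1OCc1ccccc1 | intermediate
8 | 4-(benzyloxy)-3-hydroxybenzaldehyde | O=Cc1ccc(OCc2ccccc2)c(O)c1 | starting material
9 | methyl 4-fluorobenzoate | COC(=O)c1ccc(F)cc1 | starting material
10 | methyl 4-[2-(benzyloxy)-5-formylphenoxy]benzoate | COC(=O)c1ccc(Oc2cc(C=O)ccc2OCc2ccccc2)cc1 | intermediate
11 | (3-bromobenzyl)triphenylphosphonium bromide | [Br-].Brc1cccc(C[P+](c2ccccc2)(c2ccccc2)c2ccccc2)c1 | starting material
12 | (3-bromobenzylidene)triphenylphosphorane | Brc1cccc(C=P(c2ccccc2)(c2ccccc2)c2ccccc2)c1 | intermediate (not isolated)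
13 | methyl 4-{2-(benzyloxy)-5-[2-(3-bromophenyl)ethenyl]phenoxy}benzoate (E/Z mixture) | COC(=O)c1ccc(Oc2cc(C=Cc3cccc(Br)c3)ccc2OCc2ccccc2)cc1 | intermediate
14 | (4-{2-(benzyloxy)-5-[2-(3-bromophenyl)ethenyl]phenoxy}phenyl)methanol (E/Z mixture) | OCc1ccc(Oc2cc(C=Cc3cccc(Br)c3)ccc2OCc2ccccc2)cc1 | intermediate
15 | (4-{2-(benzyloxy)-5-[2-(3-bromophenyl)ethenyl]phenoxy}benzyl)triphenylphosphonium bromide (E/Z mixture) | [Br-].Brc1cccc(C=Cc2ccc(OCc3ccccc3)c(Oc3ccc(C[P+](c4ccccc4)(c4ccccc4)c4ccccc4)cc3)c2)c1 | intermediate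
16 | (4-{2-(benzyloxy)-5-[2-(3-bromophenyl)ethenyl]phenoxy}benzylidene)triphenylphosphorane | Brc1cccc(C=Cc2ccc(OCc3ccccc3)c(Oc3ccc(C=P(c4ccccc4)(c4ccccc4)c4ccccc4)cc3)c2)c1 | intermediate (not isolated)
17 | 3,6-bis(benzyloxy)-2-[2-(4-{2-(benzyloxy)-5-[2-(3-bromophenyl)ethenyl]phenoxy}phenyl)ethenyl]-4-methoxyphenol (E/Z mixture) | COc1cc(OCc2ccccc2)c(O)c(C=Cc2ccc(Oc3cc(C=Cc4cccc(Br)c4)ccc3OCc3ccccc3)cc2)c1OCc1ccccc1 | intermediate
18 | 3,6-bis(benzyloxy)-2-[2-(4-{2-(benzyloxy)-5-[2-(3-bromophenyl)ethyl]phenoxy}phenyl)ethyl]-4-methoxyphenol | COc1cc(OCc2ccccc2)c(O)c(CCc2ccc(Oc3cc(CCc4cccc(Br)c4)ccc3OCc3ccccc3)cc2)c1OCc1ccccc1 | intermediate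
19 | macrocyclic tribenzyl ether: hydroquinone form of the target, O1, O4 and ring C oxygen benzylated | COc1cc(OCc4ccccc4)c2c(CCc3ccc(cc3)Oc3cc(ccc3OCc3ccccc3)CCc3cccc(c3)O2)c1OCc1ccccc1 | intermediate
20 | hydroquinone form of the target (ring A as the 1,4-diol) | COc1cc(O)c2c(CCc3ccc(cc3)Oc3cc(ccc3O)CCc3cccc(c3)O2)c1O | intermediate (not isolated)
21 | CNP0332646.0 | COC1=CC(=O)C2=C(CCc3ccc(cc3)Oc3cc(ccc3O)CCc3cccc(c3)O2)C1=O | target

**Count and risks**

Total step count: 12. Longest linear sequence: 8 steps (steps 1–4 and 9–12 from 1; the branch from 8 and 9 through steps 5–8 and 9–12 is equally long).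

Steps most likely to fail:

Step 11. Intermolecular etherification may outrun closure by the doubly flanked phenoxide, and bromine may be lost reductively at 110 °C. The fallback changes from a halide-based to an oxidative boron-based closure at room temperature. Setting out from 18, borylation with B2(OH)4 (Pd(OAc)2, XPhos, KOAc, EtOH, 80 °C) should give [3-(2-{4-(benzyloxy)-3-[4-(2-{3,6-bis(benzyloxy)-2-hydroxy-5-methoxyphenyl}ethyl)phenoxy]phenyl}ethyl)phenyl]boronic acid F1. Chan–Lam–Evans coupling (Cu(OAc)2, pyridine, 4 Å molecular sieves, CH2Cl2, air, rt, about 1 mM) should then form the same O5–C3 bond and come back to the route at 19.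

Step 9. Addition of the ylide to an aldehyde that is flanked on both sides and deactivated as its phenoxide may be slow, so that the ylide decomposes first. The fallback reverses the polarity of the olefination. Setting out from 14 and 7, MnO2 (CH2Cl2, rt) should oxidise 14 to 4-{2-(benzyloxy)-5-[2-(3-bromophenyl)ethenyl]phenoxy}benzaldehyde F2. NaBH4 (MeOH, 0 °C) should reduce 7 to 3,6-bis(benzyloxy)-2-(hydroxymethyl)-4-methoxyphenol F3, which PPh3·HBr (MeCN, reflux) should turn into [3,6-bis(benzyloxy)-2-hydroxy-5-methoxybenzyl]triphenylphosphonium bromide F4. KOtBu (2.2 equiv, THF) should give the potassium phenoxide ylide F5, which should add to the unhindered aldehyde F2 and come back to the route at 17.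

Step 4. Formylation at a position flanked by OH and a benzyloxy-bearing carbon may stall, and the hydroxymethyl intermediate may condense with unreacted phenol. The fallback replaces electrophilic substitution by directed ortho-metalation. Setting out from 6, MOMCl and i-Pr2NEt (CH2Cl2) should give 1,4-bis(benzyloxy)-2-methoxy-5-(methoxymethoxy)benzene F6. n-BuLi (THF, −78 to −30 °C) should lithiate the only position ortho to the methoxymethoxy group to give the aryllithium F7, and DMF should convert it into 3,6-bis(benzyloxy)-5-methoxy-2-(methoxymethoxy)benzaldehyde F8. HCl in MeOH/THF should remove the acetal and come back to the route at 7.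

**Further compounds**

F1 | step 11 | [3-(2-{4-(benzyloxy)-3-[4-(2-{3,6-bis(benzyloxy)-2-hydroxy-5-methoxyphenyl}ethyl)phenoxy]phenyl}ethyl)phenyl]boronic acid | COc1cc(OCc2ccccc2)c(O)c(CCc2ccc(Oc3cc(CCc4cccc(B(O)O)c4)ccc3OCc3ccccc3)cc2)c1OCc1ccccc1
F2 | step 9 | 4-{2-(benzyloxy)-5-[2-(3-bromophenyl)ethenyl]phenoxy}benzaldehyde (E/Z mixture) | O=Cc1ccc(Oc2cc(C=Cc3cccc(Br)c3)ccc2OCc2ccccc2)cc1
F3 | step 9 | 3,6-bis(benzyloxy)-2-(hydroxymethyl)-4-methoxyphenol | COc1cc(OCc2ccccc2)c(O)c(CO)c1OCc1ccccc1
F4 | step 9 | [3,6-bis(benzyloxy)-2-hydroxy-5-methoxybenzyl]triphenylphosphonium bromide | [Br-].COc1cc(OCc2ccccc2)c(O)c(C[P+](c2ccccc2)(c2ccccc2)c2ccccc2)c1OCc1ccccc1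
F5 | step 9 | potassium 3,6-bis(benzyloxy)-4-methoxy-2-[(triphenylphosphoranylidene)methyl]phenoxide (not isolated) | [K+].COc1cc(OCc2ccccc2)c([O-])c(C=P(c2ccccc2)(c2ccccc2)c2ccccc2)c1OCc1ccccc1
F6 | step 4 | 1,4-bis(benzyloxy)-2-methoxy-5-(methoxymethoxy)benzene | COc1cc(OCc2ccccc2)c(OCOC)cc1OCc1ccccc1
F7 | step 4 | [3,6-bis(benzyloxy)-5-methoxy-2-(methoxymethoxy)phenyl]lithium (not isolated) | COc1cc(OCc2ccccc2)c(OCOC)c([Li])c1OCc1ccccc1
F8 | step 4 | 3,6-bis(benzyloxy)-5-methoxy-2-(methoxymethoxy)benzaldehyde | COc1cc(OCc2ccccc2)c(OCOC)c(C=O)c1OCc1ccccc1
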